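The data were generated by integration on assumed constants, noise included.

Take one monomer unit on the board: at the end it sits either in a chain or free, and the average length is units in chains divided by chains begun.

| flask | free monomer | initiator | remark | time |
|---|---|---|---|---|
| maple | 0.013 M (fed, over 6.0 s) | 100 µM | run made earlier |  |
| larch | 0.030 M (fed, over 6.0 s) | 100 µM | run made earlier |  |
| alder | 0.020 M (fed, over 6.0 s) | 150 µM | run made earlier |  |
| north-east | 0.020 M (fed, over 6.0 s) | 100 µM |  | 10 min |
| south-west | 0.020 M (fed, over 1.5 s) | 100 µM |  | 10 min |

| run | time / min | monomer in chains / % | free monomer / % |
|---|---|---|---|
| maple | 2.50 | 70.1 | 30.7 |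
| maple | 5.00 | 86.3 | 14.4 |
| maple | 8.00 | 88.7 | 10.9 |
| maple | 10.0 | 89.0 | 10.1 |
| maple | 12.0 | 89.3 | 11.2 |
| larch | 1.00 | 40.8 | 58.9 |
| larch | 2.00 | 67.1 | 33.2 |
| larch | 3.00 | 79.0 | 19.4 |
| larch | 6.00 | 93.0 | 7.0 |
| larch | 12.0 | 95.3 | 4.6 |
| alder | 1.00 | 53.0 | 47.2 |
| alder | 2.00 | 78.3 | 22.0 |
| alder | 3.00 | 87.3 | 12.9 |
| alder | 6.00 | 92.7 | 7.0 |
| alder | 12.0 | 93.7 | 5.7 |

(standard deviation of a reading: 0.5 percentage points)

- the average divides the monomer in chains by the number of chains begun, living and dead together
- reactions considered so far: free monomer + initiator -> living end + monomer in chains; free monomer + living end -> monomer in chains + living end; monomer in chains + living end -> free monomer + living end; free monomer + initiator -> spent initiator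
- the earlier runs do not show the number of chains; that part of a forecast is a guess

1. which of the two ends with the longer chains by the average number of monomer units in a chain (chains begun, living or dead) ("neither" if they lie within 10 %) (north-east / south-west / neither)
2. average number of monomer units in a chain (chains begun, living or dead) at the end, north-east
3. average number of monomer units in a chain (chains begun, living or dead) at the end, south-west

Two of us argue over north-east and south-west. The first watches the feed: south-west takes its charge in 1.5 s, north-east in 6.0 s, a factor of 4.00, so south-west's chains get a head start and should end longer.

The second watches the end. In the larch run, free monomer's distance from its last reading shrinks at 0.641 /min, a reading that means a time of 93.6 s. Either feed is far shorter than that, so it is a small correction to the start, and 10 min spans 6.41 such times.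

The last readings of free monomer are 0.00146 M in maple, 0.00138 M in larch and 0.00114 M in alder, though the charges differ. Their mean is the floor, the concentration of free monomer that stays unbound at the end (the equilibrium monomer concentration of a ceiling): 0.00133 M.

So the second reckons just the correction. The charge ratio is 200, and the floor takes 13.3 off, which leaves 187 for both flasks, if each initiator begins one chain. The runs do not show that count.

The forecast says neither, with 220 for north-east and 220 for south-west, above my figure by a guessed efficiency of 0.85, and argues: “Both initiator reactions are first order in monomer, so their split does not depend on feed rate.”

The flask gives neither: 199 in north-east and 199 in south-west.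

    free monomer + initiator → living end + monomer in chains (k = 10.2 /M/s)
    free monomer + living end → monomer in chains + living end, rate k2*[living end]*[free monomer] (k = 111 /M/s)
    monomer in chains + living end → free monomer + living end, rate k3*[living end] as long as [monomer in chains] is above zero (k = 0.146 /s)
    free monomer + initiator → spent initiator (k = 0.700 /M/s)

At the end of its feed, north-east holds 4.48 × 10⁻⁵ M of living ends after 6.0 s and south-west 1.41 × 10⁻⁵ M after 1.5 s, but the dosing makes no difference to the final length . In north-east, growth and the back step ran against each other side by side: by 5.00 min initiator stood at 0 % and the back step had 49 % of its turnover up to 10 min behind it, and at 10.0 min the flask held 9.36 × 10⁻⁵ M of living ends and free monomer at 6.77 %; the floor gives 6.63 %. My gap lies in the count: those ends stand below the 100 µM charged.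

In a neighbour charged like north-east but with 0.0050 M of free monomer, the floor is 26.6 % of the charge, so the length reckons to 36.7. That flask keeps 26 % free and gives 39.2.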